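## The problem

Atom labels used throughout: the bicycle is C1–C10 (ring A = C1–C5 and C10, ring B = C5–C10), the chain carbons run C11–C17 outward from C9, and the ester carbon is C18.

- The target is a cis-fused decalin. Ring A carries the C4 gem-dimethyl group; ring B holds a tetrasubstituted C8=C9 olefin with a methyl on C8 and the C11–C18 chain on C9.
- The ring stereocentres are C5 (tertiary) and the quaternary, methyl-bearing C10. They are adjacent, so one can set the other if the second is made intramolecularly.
- The third stereocentre, C17, lies seven bonds from the ring across an achiral diene. No relay is possible, so it must arrive as a single enantiomer in its own building block.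
- The chain needs a 13E trisubstituted and a 15E disubstituted olefin, both fixed by construction.
- The C17–H bond is α to the ester and allylic. Base would epimerise it and pull the diene into conjugation, so nothing basic may follow the introduction of C17.
- The C8=C9 olefin and allylic derivatives at C11 are sensitive to acid (olefin migration, ionisation).
- C10 is flanked by the quaternary C4, so the C9–C10 bond is hard to make between two separate molecules.
- The enabling feature: ring A with its C4 gem-dimethyl group, the C5 stereocentre, the C10 methyl on an olefin and the carbons C6–C9 are the skeleton of α-ionone, so only the C9–C10 bond of ring B is missing. An oxygen on C2 makes C10 electrophilic; a β-keto ester at C8/C9 makes C9 nucleophilic. Its two carbonyl groups later become the site of the C8 methyl and the carbon C11.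

## Retrosynthesis

**Target 24 to alkyne 15 and iodo ester 22.** The C14–C15 bond is cut, together with the C13–CH3 bond. Syn-methylalumination of 15 gives alkenylalane 23, which fixes the 13E geometry; coupling with 22 keeps both olefin geometries. The neighbouring cuts are weaker: olefination at C15=C16 needs an ylide or sulfone anion next to an epimerisable centre, and olefination of a C13 methyl ketone gives poor E/Z control. The precursors are a ring piece without chain stereochemistry and a five-carbon ester. The forward reaction must run without base so that C17 arrives and stays intact.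

**Iodo ester 22 to hydroxy ester 16.** The alkenyl iodide goes back to aldehyde 18 by a one-carbon olefination, via silyl ether 19. The ester goes back through acid 21 to alcohol 20. The two ends of 16 are thereby exchanged: its ester carbon becomes C16 and its CH2OH becomes C18. Keeping the original ester as C18 would require a 2-formylpropanoate, which racemises by enolisation. Protection as 17 covers the reduction and the olefination. The forward steps must be non-basic and E-selective.

**Alkyne 15 to bromide 12 and silylpropyne 13.** The C11–C12 bond is cut; silylated alkyne 14 is the intermediate. A cut at C12–C13 would need a homoallylic electrophile, which means one more carbon on the ring piece. Bromide 12 comes from alcohol 11 and this from ester 10, whose ester carbon is C11. The forward alkylation must go SN2 and not SN2'.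

**Ester 10 to keto ester 6.** Two functional-group changes are undone. The C2 methylene goes back through tosylhydrazone 9 to ketone 8. The C8–CH3 bond goes back through enol triflate 7 to the enol oxygen of 6. The methyl is installed first, because a hydrazide would not distinguish the two carbonyl groups of 6. Both oxygens are exactly the activators the ring closure needs, so nothing is added only to be removed, except the C2 oxygen.

**Keto ester 6 to enone 5.** The C9–C10 bond is cut. Of the bonds of ring B it is the only one whose cleavage leaves the ionone chain intact and puts the new stereocentre beside the existing one. Two rings and two stereocentres become one ring and one stereocentre. The forward reaction must close cis and must not racemise C5.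

**Enone 5 to (R)-α-ionone 1.** The C2 oxygen is removed (allylic oxidation of 4 in the forward sense). The C9–C11 bond is cut to ketone 2 and dimethyl carbonate 3. Ketone 2 is the conjugate reduction product of 1. The ester is introduced before the enone exists, because a ring enone would not survive NaH. The conjugate reduction comes first, because the doubly allylic C–H of 1 is the point where the stereocentre could be lost.

## Roads not taken

**Alternative 1: anionic oxy-Cope rearrangement.**
- Cut: the C1–C10 bond of ring A is made while a C3–C8 bond of a bridged precursor is broken. The precursor is 6-(but-3-en-1-yl)-2-ethenyl-1,3,3,5-tetramethylbicyclo[2.2.2]oct-5-en-2-ol A2, with the ethenyl group over the olefinic bridge.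
- Forward step: [3,3] shift of its potassium alkoxide gives (4aS,8aS)-5-(but-3-en-1-yl)-1,1,4a,6-tetramethyl-3,4,4a,7,8,8a-hexahydronaphthalen-2(1H)-one A1.
- Merits: the shift is suprafacial on a rigid frame, so the cis fusion and quaternary C10 are certain. It is irreversible because an enolate results. A1 already has the C8 methyl, the C8=C9 olefin and four chain carbons.
- Weak points: A2 has three stereocentres, two of them quaternary bridgeheads, and must itself be one enantiomer. That calls for an asymmetric cycloaddition of a heavily substituted cyclohexadiene and a face-selective vinyl addition to a ketone between two quaternary carbons. The C3 ketone of A1 must still be deleted. The butenyl end must become the methyl-branched E-olefin through a methyl ketone olefination with mediocre geometry control.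
- Comparison: the ring-forming event is more dependable than the reversible, sterically pressed Michael addition chosen here. Against that the chosen plan sets a precursor with one purchased stereocentre, reached in three steps, and a chain olefin set by syn-carbometallation.

**Alternative 2: asymmetric quinone Diels–Alder reaction.**
- Cut: both C1–C10 and C4–C5 of ring A, leaving 2,6-dimethyl-1,4-benzoquinone A4 (the future ring B) and 4-methylpenta-1,3-diene A5.
- Forward step: cycloaddition under a chiral cationic boron Lewis acid gives cis-fused 2,5,5,8a-tetramethyl-4a,5,8,8a-tetrahydronaphthalene-1,4-dione A3.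
- Merits: it is the only road that creates both ring-fusion centres at once, catalytically, from two cheap achiral compounds. The cis fusion is intrinsic, and no enantiopure terpene is needed.
- Weak points: A5 carries a Z-methyl on its terminus, so its s-cis conformer is strained and it is a poor diene. It must bond through its fully substituted terminus, and A4 must react at a methyl-bearing double bond. A3 has oxygen on C6 and C9, an olefin at C7=C8 instead of C8=C9 and another at C2=C3. One carbonyl and one olefin must be removed selectively, and the C9 carbonyl next to quaternary C10 must accept the chain and become the tetrasubstituted olefin.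
- Comparison: it is shorter to a bicyclic core and catalytic in chirality, and in that respect better. The chosen plan answers with functional groups that are all used: the C8 oxygen becomes the methyl site, the ester carbon becomes C11, and only the C2 oxygen is excised.

**Alternative 3: radical closure of ring A.**
- Cut: C4–C5, from (4S)-2,4-dimethyl-3-[2-(2-methyl-1,3-dioxolan-2-yl)ethyl]-4-(4-methylpent-4-en-1-yl)cyclohexa-2,5-dien-1-one A7.
- Forward step: iron-catalysed hydrogen-atom transfer from a silane to the isopropenyl group gives the tertiary C4 radical. It adds to C5 of the unsubstituted enone arm and gives cis-fused 3,4a,8,8-tetramethyl-4-[2-(2-methyl-1,3-dioxolan-2-yl)ethyl]-4a,5,6,7,8,8a-hexahydronaphthalen-2(1H)-one A6.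
- Merits: a radical conjugate addition has an early transition state and is irreversible, so congestion matters little. A6 already has the C8 methyl, the C8=C9 olefin and five chain carbons.
- Weak points: the only stereocentre of A7 is quaternary C10, which no chiral-pool compound supplies. The C7 carbonyl of A6 is conjugated to C8=C9, so deleting it without moving or reducing that olefin is harder than deleting an isolated ketone. The masked C13 ketone must later be olefinated with only moderate E control.
- Comparison: the ring closure is probably the more reliable of the two. The chosen plan sets against it a purchased absolute configuration, an isolated ketone to delete, and a C13=C14 geometry fixed by carbometallation.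

Key step: step 4

Assumption: (R)-α-ionone 1 is bought as the single enantiomer; keto ester 6 is written as its enol tautomer and hydrazone 9 as a mixture of C=N isomers, neither of which affects the route.

## Steps

Step 1
Reactants: 1 (3E)-4-[(1R)-2,6,6-trimethylcyclohex-2-en-1-yl]but-3-en-2-one, (R)-α-ionone
Product: 2 4-[(1R)-2,6,6-trimethylcyclohex-2-en-1-yl]butan-2-one
Conditions: [(Ph3P)CuH]6 (0.35 equiv), H2O (5 equiv), toluene, rt
Reagents that add atoms: none
Why: Copper hydride conjugate reduction (Stryker reduction): hydride goes only to the β-carbon of the side-chain enone and water protonates the copper enolate; the isolated ring olefin is untouched and, with no base present, the doubly allylic C–H of the stereocentre is never ionised, so the R configuration should be kept.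

Step 2
Reactants: 2 4-[(1R)-2,6,6-trimethylcyclohex-2-en-1-yl]butan-2-one; 3 dimethyl carbonate
Product: 4 methyl 3-oxo-5-[(1R)-2,6,6-trimethylcyclohex-2-en-1-yl]pentanoate
Conditions: NaH (2.5 equiv), dimethyl carbonate (5 equiv), THF, reflux; 1 M HCl work-up
Reagents that add atoms: none
Why: Crossed Claisen condensation of the methyl ketone with dimethyl carbonate; acylation at the methyl group is driven by irreversible deprotonation of the β-keto ester formed, and the stereocentre, now only allylic, is not acidic.

Step 3
Reactants: 4 methyl 3-oxo-5-[(1R)-2,6,6-trimethylcyclohex-2-en-1-yl]pentanoate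
Product: 5 methyl 3-oxo-5-[(1R)-2,6,6-trimethyl-4-oxocyclohex-2-en-1-yl]pentanoate
Conditions: Rh2(cap)4 (1 mol %), t-BuOOH (70% aq., 5 equiv), 1,2-dichloroethane, 40 °C
Reagents that add atoms: tert-butyl hydroperoxide, CC(C)(C)OO
Why: Radical allylic oxidation with t-BuOOH catalysed by Rh2(cap)4: the tert-butylperoxy radical abstracts the weakest and least hindered allylic hydrogen (ring CH2 next to the olefinic CH), the allyl radical is capped as a mixed peroxide and this collapses to the enone; the hindered tertiary allylic C–H and the stronger C–H bonds of the keto ester should react more slowly, and the base-free medium keeps the keto ester un-ionised and the stereocentre, now γ to the new carbonyl, intact.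

Step 4
Reactants: 5 methyl 3-oxo-5-[(1R)-2,6,6-trimethyl-4-oxocyclohex-2-en-1-yl]pentanoate
Product: 6 methyl (4aR,8aS)-2-hydroxy-5,5,8a-trimethyl-7-oxo-3,4,4a,5,6,7,8,8a-octahydronaphthalene-1-carboxylate
Conditions: Cs2CO3 (0.3 equiv), MeCN, 25 → 45 °C
Reagents that add atoms: none
Why: Catalytic carbonate ionises only the β-keto ester (far more acidic than the γ-hydrogen of the enone at C5), and the enolate carbon C9 adds to C10 of the ring enone in an intramolecular Michael addition; proton transfer from the new C1–C2 enolate to give the chelated enol of the product returns the base. The closest known reaction type is the base-mediated cyclisation of tethered β-keto esters onto cyclohexenones, which gives cis-fused bicycles. Ring B closes in the 6-exo-trig mode, since of the acceptor olefin C1=C10 only C10 enters the new ring. The one new stereocentre, quaternary C10, is controlled by C5: the three-atom tether C6–C7–C8 can bring C9 only to the enone face on which it is attached, by axial attack anti to the pseudoaxial H5, so the C9–C10 bond forms cis to C5–C6 and the C10 methyl ends cis to H5. C-alkylation is expected to prevail over the reversible oxa-Michael pathway because the carbon adduct is held as a stabilised enol(ate). The step needs C5 to keep its configuration; the weak base, buffered by the keto ester itself, secures this, and after closure C5 is no longer vinylogous to a carbonyl. The incoming carbon passes the axial C4 methyl and the acceptor is β,β-disubstituted, which is why a polar aprotic solvent, the caesium counter-ion and gentle warming are specified.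

Step 5
Reactants: 6 methyl (4aR,8aS)-2-hydroxy-5,5,8a-trimethyl-7-oxo-3,4,4a,5,6,7,8,8a-octahydronaphthalene-1-carboxylate
Product: 7 methyl (4aR,8aS)-5,5,8a-trimethyl-7-oxo-2-(trifluoromethanesulfonyloxy)-3,4,4a,5,6,7,8,8a-octahydronaphthalene-1-carboxylate
Conditions: NaH (1.05 equiv), THF, 0 °C; PhNTf2 (1.2 equiv), 0 °C → rt
Reagents that add atoms: N-phenylbis(trifluoromethanesulfonimide), O=S(=O)(N(c1ccccc1)S(=O)(=O)C(F)(F)F)C(F)(F)F
Why: O-Sulfonylation of the sodium enolate of the cyclic β-keto ester gives the enol triflate; one equivalent of NaH removes only the enolic proton, so the C2 ketone is left alone, and once C9 is locked as sp2 the ring can no longer reopen by retro-Michael reaction.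

Step 6
Reactants: 7 methyl (4aR,8aS)-5,5,8a-trimethyl-7-oxo-2-(trifluoromethanesulfonyloxy)-3,4,4a,5,6,7,8,8a-octahydronaphthalene-1-carboxylate
Product: 8 methyl (4aR,8aS)-2,5,5,8a-tetramethyl-7-oxo-3,4,4a,5,6,7,8,8a-octahydronaphthalene-1-carboxylate
Conditions: CuI (3 equiv), MeLi (6 equiv), Et2O, 0 °C; then 7, THF, −78 → −30 °C; aq. NH4Cl/NH3
Reagents that add atoms: lithium dimethylcuprate Me2CuLi, [Li+].C[Cu-]C
Why: Addition–elimination of the Gilman reagent at the β-carbon of the β-triflyloxy enoate, the classical way from cyclic β-keto esters to β-methyl enoates, places the C8 methyl on the tetrasubstituted olefin; at low temperature the cuprate should not add to the saturated C2 ketone, which is flanked by two neopentyl-type CH2 groups.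

Step 7
Reactants: 8 methyl (4aR,8aS)-2,5,5,8a-tetramethyl-7-oxo-3,4,4a,5,6,7,8,8a-octahydronaphthalene-1-carboxylate
Product: 9 methyl (4aR,8aS)-2,5,5,8a-tetramethyl-7-[2-(4-methylbenzenesulfonyl)hydrazinylidene]-3,4,4a,5,6,7,8,8a-octahydronaphthalene-1-carboxylate
Conditions: TsNHNH2 (1.3 equiv), MeOH, 60 °C
Reagents that add atoms: p-toluenesulfonyl hydrazide, Cc1ccc(cc1)S(=O)(=O)NN
Why: Hydrazone formation at the only ketone; the tetrasubstituted enoate offers neither a comparably reactive carbonyl nor an accessible β-carbon, and the C=N geometry is of no consequence.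

Step 8
Reactants: 9 methyl (4aR,8aS)-2,5,5,8a-tetramethyl-7-[2-(4-methylbenzenesulfonyl)hydrazinylidene]-3,4,4a,5,6,7,8,8a-octahydronaphthalene-1-carboxylate
Product: 10 methyl (4aR,8aS)-2,5,5,8a-tetramethyl-3,4,4a,5,6,7,8,8a-octahydronaphthalene-1-carboxylate
Conditions: catecholborane (3 equiv), CHCl3, 0 °C → rt; then NaOAc·3H2O, reflux
Reagents that add atoms: none
Why: Mild variant of the Caglioti reduction: hydride from catecholborane adds to the C=N bond, acetate then triggers loss of sulfinate and dinitrogen to leave the CH2 group; the ester and the tetrasubstituted olefin are inert to the borane under these conditions and no stereocentre is touched.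

Step 9
Reactants: 10 methyl (4aR,8aS)-2,5,5,8a-tetramethyl-3,4,4a,5,6,7,8,8a-octahydronaphthalene-1-carboxylate
Product: 11 [(4aR,8aS)-2,5,5,8a-tetramethyl-3,4,4a,5,6,7,8,8a-octahydronaphthalen-1-yl]methanol
Conditions: i-Bu2AlH (3 equiv), CH2Cl2, −78 → 0 °C; aq. sodium potassium tartrate
Reagents that add atoms: none
Why: 1,2-Reduction of the conjugated ester to the primary allylic alcohol; the fully substituted β-carbon rules out conjugate reduction.

Step 10
Reactants: 11 [(4aR,8aS)-2,5,5,8a-tetramethyl-3,4,4a,5,6,7,8,8a-octahydronaphthalen-1-yl]methanol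
Product: 12 (4aR,8aS)-1-(bromomethyl)-2,5,5,8a-tetramethyl-3,4,4a,5,6,7,8,8a-octahydronaphthalene
Conditions: PBr3 (0.4 equiv), pyridine (cat.), Et2O, 0 °C; used without purification
Reagents that add atoms: phosphorus tribromide, BrP(Br)Br
Why: Bromination of the primary allylic alcohol through its phosphite ester with SN2 displacement at the unhindered CH2; low temperature and a trace of pyridine suppress acid-induced olefin migration, and the labile bromide is used at once.

Step 11
Reactants: 12 (4aR,8aS)-1-(bromomethyl)-2,5,5,8a-tetramethyl-3,4,4a,5,6,7,8,8a-octahydronaphthalene; 13 trimethyl(prop-1-yn-1-yl)silane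
Product: 15 (4aR,8aS)-1-(but-3-yn-1-yl)-2,5,5,8a-tetramethyl-3,4,4a,5,6,7,8,8a-octahydronaphthalene, via silylated alkyne 14 (not isolated)
Conditions: 13 (1.5 equiv), n-BuLi (1.4 equiv), THF, −78 °C; then 12, −78 → 0 °C; then MeOH, K2CO3, rt
Reagents that add atoms: none
Why: SN2 alkylation of the propargylic lithium reagent with the primary allylic bromide forms the C11–C12 bond (the silyl group directs reaction to the propargyl terminus, and SN2' attack at the fully substituted C8 is sterically excluded); K2CO3 in methanol then cleaves the alkynyl–silicon bond in the same flask.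

Step 12
Reactants: 16 methyl (2S)-3-hydroxy-2-methylpropanoate
Product: 17 methyl (2S)-3-[(tert-butyldimethylsilyl)oxy]-2-methylpropanoate
Conditions: TBSCl (1.1 equiv), imidazole (1.5 equiv), CH2Cl2, 0 °C → rt
Reagents that add atoms: tert-butyldimethylsilyl chloride, CC(C)(C)[Si](C)(C)Cl
Why: Standard silyl ether formation at the primary alcohol; the stereocentre is not involved.

Step 13
Reactants: 17 methyl (2S)-3-[(tert-butyldimethylsilyl)oxy]-2-methylpropanoate
Product: 18 (2S)-3-[(tert-butyldimethylsilyl)oxy]-2-methylpropanal
Conditions: i-Bu2AlH (1.05 equiv), CH2Cl2, −78 °C; MeOH, aq. sodium potassium tartrate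
Reagents that add atoms: none
Why: Partial reduction of the methyl ester at −78 °C, where the tetrahedral aluminium hemiacetal persists until the quench; the α-stereogenic aldehyde is configurationally labile and is therefore taken straight into the next step.

Step 14
Reactants: 18 (2S)-3-[(tert-butyldimethylsilyl)oxy]-2-methylpropanal
Product: 19 tert-butyl{[(2R,3E)-4-iodo-2-methylbut-3-en-1-yl]oxy}dimethylsilane
Conditions: CrCl2 (6 equiv), CHI3 (2 equiv), dioxane–THF (6:1), 0 °C → rt
Reagents that add atoms: iodoform, IC(I)I
Why: Takai olefination: the geminal dichromium species from CHI3 and CrCl2 adds to the aldehyde and eliminates to the E-alkenyl iodide; the reagent is not basic, so the α-stereocentre should be retained (the descriptor changes from S to R only because the priorities change).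

Step 15
Reactants: 19 tert-butyl{[(2R,3E)-4-iodo-2-methylbut-3-en-1-yl]oxy}dimethylsilane
Product: 20 (2R,3E)-4-iodo-2-methylbut-3-en-1-ol
Conditions: CSA (10 mol %), MeOH, 0 °C → rt
Reagents that add atoms: none
Why: Acid-catalysed methanolysis of the primary silyl ether; the alkenyl iodide and the stereocentre are stable to these conditions.

Step 16
Reactants: 20 (2R,3E)-4-iodo-2-methylbut-3-en-1-ol
Product: 21 (2R,3E)-4-iodo-2-methylbut-3-enoic acid
Conditions: TEMPO (20 mol %), PhI(OAc)2 (2.2 equiv), MeCN–H2O (1:1), rt
Reagents that add atoms: water, O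
Why: TEMPO-catalysed oxidation with PhI(OAc)2 as terminal oxidant takes the primary alcohol through the aldehyde hydrate to the acid in one operation; the weakly acidic medium and the short lifetime of the aldehyde should limit epimerisation at the α-carbon and olefin migration.

Step 17
Reactants: 21 (2R,3E)-4-iodo-2-methylbut-3-enoic acid
Product: 22 methyl (2R,3E)-4-iodo-2-methylbut-3-enoate
Conditions: Me3SiCHN2 (1.2 equiv), MeOH–toluene (1:3), 0 °C
Reagents that add atoms: (trimethylsilyl)diazomethane, C[Si](C)(C)C=[N+]=[N-]
Why: Base-free methyl esterification of the acid; no enolate is formed, so the allylic α-stereocentre and the E-olefin should be preserved.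

Step 18
Reactants: 15 (4aR,8aS)-1-(but-3-yn-1-yl)-2,5,5,8a-tetramethyl-3,4,4a,5,6,7,8,8a-octahydronaphthalene; 22 methyl (2R,3E)-4-iodo-2-methylbut-3-enoate
Product: 24 methyl (2R,3E,5E)-2,6-dimethyl-8-[(4aR,8aS)-2,5,5,8a-tetramethyl-3,4,4a,5,6,7,8,8a-octahydronaphthalen-1-yl]octa-3,5-dienoate, via alkenylalane 23 (not isolated)
Conditions: AlMe3 (2 equiv), Cp2ZrCl2 (0.25 equiv), CH2Cl2, 0 °C → rt; volatiles removed; then 22 (1.1 equiv), ZnCl2 (cat.), Pd(PPh3)4 (5 mol %), THF, rt
Reagents that add atoms: trimethylaluminium, C[Al](C)C
Why: Zirconium-catalysed methylalumination of the terminal alkyne (Negishi carboalumination) adds CH3 and Al syn with Al at the terminus, which fixes the 13E geometry; the alkenylalane then undergoes palladium/zinc co-catalysed Negishi coupling with the alkenyl iodide (oxidative addition to zerovalent palladium, transmetallation, reductive elimination) with retention at both sp2 carbons, and since no base is present the C17 stereocentre brought in with 22 should survive.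

## Compound list

1 | (3E)-4-[(1R)-2,6,6-trimethylcyclohex-2-en-1-yl]but-3-en-2-one, (R)-α-ionone | CC(=O)/C=C/[C@H]1C(C)=CCCC1(C)C | starting material
2 | 4-[(1R)-2,6,6-trimethylcyclohex-2-en-1-yl]butan-2-one | CC(=O)CC[C@H]1C(C)=CCCC1(C)C | intermediate
3 | dimethyl carbonate | COC(=O)OC | starting material
4 | methyl 3-oxo-5-[(1R)-2,6,6-trimethylcyclohex-2-en-1-yl]pentanoate | COC(=O)CC(=O)CC[C@H]1C(C)=CCCC1(C)C | intermediate
5 | methyl 3-oxo-5-[(1R)-2,6,6-trimethyl-4-oxocyclohex-2-en-1-yl]pentanoate | COC(=O)CC(=O)CC[C@H]1C(C)=CC(=O)CC1(C)C | intermediate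
6 | methyl (4aR,8aS)-2-hydroxy-5,5,8a-trimethyl-7-oxo-3,4,4a,5,6,7,8,8a-octahydronaphthalene-1-carboxylate (cis-fused, enol form) | COC(=O)C1=C(O)CC[C@@H]2C(C)(C)CC(=O)C[C@]12C | intermediate
7 | methyl (4aR,8aS)-5,5,8a-trimethyl-7-oxo-2-(trifluoromethanesulfonyloxy)-3,4,4a,5,6,7,8,8a-octahydronaphthalene-1-carboxylate | COC(=O)C1=C(OS(=O)(=O)C(F)(F)F)CC[C@@H]2C(C)(C)CC(=O)C[C@]12C | intermediate
8 | methyl (4aR,8aS)-2,5,5,8a-tetramethyl-7-oxo-3,4,4a,5,6,7,8,8a-octahydronaphthalene-1-carboxylate | COC(=O)C1=C(C)CC[C@@H]2C(C)(C)CC(=O)C[C@]12C | intermediate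
9 | methyl (4aR,8aS)-2,5,5,8a-tetramethyl-7-[2-(4-methylbenzenesulfonyl)hydrazinylidene]-3,4,4a,5,6,7,8,8a-octahydronaphthalene-1-carboxylate | COC(=O)C1=C(C)CC[C@@H]2C(C)(C)CC(=NNS(=O)(=O)c3ccc(C)cc3)C[C@]12C | intermediate
10 | methyl (4aR,8aS)-2,5,5,8a-tetramethyl-3,4,4a,5,6,7,8,8a-octahydronaphthalene-1-carboxylate | COC(=O)C1=C(C)CC[C@@H]2C(C)(C)CCC[C@]12C | intermediate
11 | [(4aR,8aS)-2,5,5,8a-tetramethyl-3,4,4a,5,6,7,8,8a-octahydronaphthalen-1-yl]methanol | OCC1=C(C)CC[C@@H]2C(C)(C)CCC[C@]12C | intermediate
12 | (4aR,8aS)-1-(bromomethyl)-2,5,5,8a-tetramethyl-3,4,4a,5,6,7,8,8a-octahydronaphthalene | BrCC1=C(C)CC[C@@H]2C(C)(C)CCC[C@]12C | intermediate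
13 | trimethyl(prop-1-yn-1-yl)silane | CC#C[Si](C)(C)C | starting material
14 | trimethyl{4-[(4aR,8aS)-2,5,5,8a-tetramethyl-3,4,4a,5,6,7,8,8a-octahydronaphthalen-1-yl]but-1-yn-1-yl}silane | C[Si](C)(C)C#CCCC1=C(C)CC[C@@H]2C(C)(C)CCC[C@]12C | intermediate
15 | (4aR,8aS)-1-(but-3-yn-1-yl)-2,5,5,8a-tetramethyl-3,4,4a,5,6,7,8,8a-octahydronaphthalene | C#CCCC1=C(C)CC[C@@H]2C(C)(C)CCC[C@]12C | intermediate
16 | methyl (2S)-3-hydroxy-2-methylpropanoate | COC(=O)[C@@H](C)CO | starting material
17 | methyl (2S)-3-[(tert-butyldimethylsilyl)oxy]-2-methylpropanoate | COC(=O)[C@@H](C)CO[Si](C)(C)C(C)(C)C | intermediate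
18 | (2S)-3-[(tert-butyldimethylsilyl)oxy]-2-methylpropanal | O=C[C@@H](C)CO[Si](C)(C)C(C)(C)C | intermediate
19 | tert-butyl{[(2R,3E)-4-iodo-2-methylbut-3-en-1-yl]oxy}dimethylsilane | I/C=C/[C@@H](C)CO[Si](C)(C)C(C)(C)C | intermediate
20 | (2R,3E)-4-iodo-2-methylbut-3-en-1-ol | I/C=C/[C@@H](C)CO | intermediate
21 | (2R,3E)-4-iodo-2-methylbut-3-enoic acid | I/C=C/[C@@H](C)C(=O)O | intermediate
22 | methyl (2R,3E)-4-iodo-2-methylbut-3-enoate | COC(=O)[C@H](C)/C=C/I | intermediate
23 | dimethyl{(1E)-2-methyl-4-[(4aR,8aS)-2,5,5,8a-tetramethyl-3,4,4a,5,6,7,8,8a-octahydronaphthalen-1-yl]but-1-en-1-yl}alumane | C[Al](C)/C=C(\C)CCC1=C(C)CC[C@@H]2C(C)(C)CCC[C@]12C | intermediate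
24 | methyl (2R,3E,5E)-2,6-dimethyl-8-[(4aR,8aS)-2,5,5,8a-tetramethyl-3,4,4a,5,6,7,8,8a-octahydronaphthalen-1-yl]octa-3,5-dienoate | COC(=O)[C@H](C)/C=C/C=C(\C)CCC1=C(C)CC[C@@H]2C(C)(C)CCC[C@]12C | target

## Step count and least certain steps

Total step count: 18. Longest linear sequence: 12 (steps 1–11 and 18); the second branch (steps 12–17) has 6 steps before the union.

**Step 4 (key step).** The most likely failure is slow or incomplete ring closure: the nucleophile must reach a β,β-disubstituted enone carbon past the axial C4 methyl. Retro-Michael equilibration under base could also return open-chain material or erode the cis selectivity. The fallback sets out from 5 and comes back at 6. The keto ester is silylated selectively (Me3SiCl, Et3N; the ring enone is not enolised under these conditions) to methyl 3-[(trimethylsilyl)oxy]-5-[(1R)-2,6,6-trimethyl-4-oxocyclohex-2-en-1-yl]pent-2-enoate F1. F1 is then closed by an intramolecular Mukaiyama–Michael addition (TiCl4, CH2Cl2, −78 °C). The same C9–C10 bond and ring B form, but under Lewis-acid activation of the acceptor and kinetic, irreversible control; aqueous work-up gives 6.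

**Step 3.** The most likely failure is competing oxidation: hydrogen abstraction or peroxidation at the doubly activated CH2 of the keto ester, or at the tertiary allylic C–H of the stereocentre. The fallback sets out from 4 and comes back at 5. The keto group is masked with ethylene glycol (TsOH cat., benzene, water removal) as methyl 2-(2-{2-[(1R)-2,6,6-trimethylcyclohex-2-en-1-yl]ethyl}-1,3-dioxolan-2-yl)acetate F2. The same allylic oxidation on F2 gives methyl 2-(2-{2-[(1R)-2,6,6-trimethyl-4-oxocyclohex-2-en-1-yl]ethyl}-1,3-dioxolan-2-yl)acetate F3. Mild aqueous acid (PPTS, acetone–water) releases 5.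

**Step 8.** The most likely failure is incomplete hydride delivery to the hindered hydrazone, or loss of sulfinate before reduction with elimination to olefins. The fallback sets out from 8 (bypassing 9) and comes back at 10 by a Barton–McCombie deoxygenation. NaBH4 in MeOH reduces the ketone to methyl (4aR,8aS)-7-hydroxy-2,5,5,8a-tetramethyl-3,4,4a,5,6,7,8,8a-octahydronaphthalene-1-carboxylate F4 (either C7 epimer serves). 1,1'-Thiocarbonyldiimidazole with DMAP gives methyl (4aR,8aS)-7-[(1H-imidazol-1-ylcarbonothioyl)oxy]-2,5,5,8a-tetramethyl-3,4,4a,5,6,7,8,8a-octahydronaphthalene-1-carboxylate F5. Bu3SnH with AIBN in hot toluene then gives 10.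

**Step 18.** The most likely failure is erosion of configuration at C17, or attack of aluminium species on the ester, during the one-flask carboalumination and coupling; incomplete regiocontrol in the methylalumination is a lesser concern. The fallback sets out from 15 and 19 and comes back at 24. Alkenylalane 23 is coupled under the same conditions with silyl ether 19, which has no acidic C–H, to give tert-butyl({(2R,3E,5E)-2,6-dimethyl-8-[(4aR,8aS)-2,5,5,8a-tetramethyl-3,4,4a,5,6,7,8,8a-octahydronaphthalen-1-yl]octa-3,5-dien-1-yl}oxy)dimethylsilane F6. Methanolysis (CSA, MeOH) gives (2R,3E,5E)-2,6-dimethyl-8-[(4aR,8aS)-2,5,5,8a-tetramethyl-3,4,4a,5,6,7,8,8a-octahydronaphthalen-1-yl]octa-3,5-dien-1-ol F7. TEMPO/PhI(OAc)2 oxidation gives (2R,3E,5E)-2,6-dimethyl-8-[(4aR,8aS)-2,5,5,8a-tetramethyl-3,4,4a,5,6,7,8,8a-octahydronaphthalen-1-yl]octa-3,5-dienoic acid F8. Me3SiCHN2 in methanol then gives 24.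

## Further compounds

F1 | step 4 | methyl 3-[(trimethylsilyl)oxy]-5-[(1R)-2,6,6-trimethyl-4-oxocyclohex-2-en-1-yl]pent-2-enoate (E/Z mixture) | COC(=O)C=C(CC[C@H]1C(C)=CC(=O)CC1(C)C)O[Si](C)(C)C
F2 | step 3 | methyl 2-(2-{2-[(1R)-2,6,6-trimethylcyclohex-2-en-1-yl]ethyl}-1,3-dioxolan-2-yl)acetate | COC(=O)CC1(CC[C@H]2C(C)=CCCC2(C)C)OCCO1
F3 | step 3 | methyl 2-(2-{2-[(1R)-2,6,6-trimethyl-4-oxocyclohex-2-en-1-yl]ethyl}-1,3-dioxolan-2-yl)acetate | COC(=O)CC1(CC[C@H]2C(C)=CC(=O)CC2(C)C)OCCO1
F4 | step 8 | methyl (4aR,8aS)-7-hydroxy-2,5,5,8a-tetramethyl-3,4,4a,5,6,7,8,8a-octahydronaphthalene-1-carboxylate (C7 epimers) | COC(=O)C1=C(C)CC[C@@H]2C(C)(C)CC(O)C[C@]12C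
F5 | step 8 | methyl (4aR,8aS)-7-[(1H-imidazol-1-ylcarbonothioyl)oxy]-2,5,5,8a-tetramethyl-3,4,4a,5,6,7,8,8a-octahydronaphthalene-1-carboxylate (C7 epimers) | COC(=O)C1=C(C)CC[C@@H]2C(C)(C)CC(OC(=S)n3ccnc3)C[C@]12C
F6 | step 18 | tert-butyl({(2R,3E,5E)-2,6-dimethyl-8-[(4aR,8aS)-2,5,5,8a-tetramethyl-3,4,4a,5,6,7,8,8a-octahydronaphthalen-1-yl]octa-3,5-dien-1-yl}oxy)dimethylsilane | CC(C)(C)[Si](C)(C)OC[C@H](C)/C=C/C=C(\C)CCC1=C(C)CC[C@@H]2C(C)(C)CCC[C@]12C
F7 | step 18 | (2R,3E,5E)-2,6-dimethyl-8-[(4aR,8aS)-2,5,5,8a-tetramethyl-3,4,4a,5,6,7,8,8a-octahydronaphthalen-1-yl]octa-3,5-dien-1-ol | OC[C@H](C)/C=C/C=C(\C)CCC1=C(C)CC[C@@H]2C(C)(C)CCC[C@]12C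
F8 | step 18 | (2R,3E,5E)-2,6-dimethyl-8-[(4aR,8aS)-2,5,5,8a-tetramethyl-3,4,4a,5,6,7,8,8a-octahydronaphthalen-1-yl]octa-3,5-dienoic acid | OC(=O)[C@H](C)/C=C/C=C(\C)CCC1=C(C)CC[C@@H]2C(C)(C)CCC[C@]12C
A1 | alternative 1 | (4aS,8aS)-5-(but-3-en-1-yl)-1,1,4a,6-tetramethyl-3,4,4a,7,8,8a-hexahydronaphthalen-2(1H)-one | C=CCCC1=C(C)CC[C@@H]2C(C)(C)C(=O)CC[C@]12C
A2 | alternative 1 | 6-(but-3-en-1-yl)-2-ethenyl-1,3,3,5-tetramethylbicyclo[2.2.2]oct-5-en-2-ol (ethenyl over the olefinic bridge) | C=C[C@]1(O)C(C)(C)[C@H]2CC[C@]1(C)C(CCC=C)=C2C
A3 | alternative 2 | cis-fused 2,5,5,8a-tetramethyl-4a,5,8,8a-tetrahydronaphthalene-1,4-dione | O=C1C(C)=CC(=O)[C@@H]2C(C)(C)C=CC[C@]12C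
A4 | alternative 2 | 2,6-dimethyl-1,4-benzoquinone | CC1=CC(=O)C=C(C)C1=O
A5 | alternative 2 | 4-methylpenta-1,3-diene | C=CC=C(C)C
A6 | alternative 3 | cis-fused 3,4a,8,8-tetramethyl-4-[2-(2-methyl-1,3-dioxolan-2-yl)ethyl]-4a,5,6,7,8,8a-hexahydronaphthalen-2(1H)-one | CC1(CCC2=C(C)C(=O)C[C@@H]3C(C)(C)CCC[C@]23C)OCCO1
A7 | alternative 3 | (4S)-2,4-dimethyl-3-[2-(2-methyl-1,3-dioxolan-2-yl)ethyl]-4-(4-methylpent-4-en-1-yl)cyclohexa-2,5-dien-1-one | CC1(CCC2=C(C)C(=O)C=C[C@]2(C)CCCC(C)=C)OCCO1
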